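**Retrosynthetic overview**

1. The route rests on the C2(=O)–C3–C4–C5(Me)=C6 unit of the ten-membered ring (C1–C10), a γ,δ-unsaturated ketone and hence a Claisen retron. Ten-membered ketone 35 comes from the eight-membered 2-methylene oxocane 34 (ring O, C2, C1, C10, C9, C8, C7, C6) that carries the isopropenyl group (C5, C4, C16) on C6.
2. 34 comes from lactone 33 (Petasis methylenation) and seco acid 31 (Shiina lactonisation). The C6 carbinol arises from isopropenylmagnesium bromide and aldehyde 27.
3. The C7/C8 diol arises by cis-dihydroxylation of butenolide 22 on the face anti to ring A. 22 comes from a Ni/Cr coupling (C8–C9) of ring-A aldehyde 13 with (Z)-iodoenoate 20, itself made from the Roche ester 14.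
4. Ring A (13) comes from a catalytic asymmetric Diels–Alder reaction of diene 2 with enal ester 3, then Saegusa oxidation, triflate reduction to the ring diene and α-face dihydroxylation.
5. Ring order: ring A, temporary butenolide, eight-membered lactone and enol ether, ten-membered carbocycle (step 27), γ-lactone (C19 to O7), acetates last.

Key step: step 27

Remark (locants): briarane locants are used throughout; β is the face of ring A that carries the C15 methyl.
Assumption: the catalyst antipodes named in steps 2 and 16 follow the accepted induction models; if the sense were opposite, the other antipode would be used.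

**Route**

Step 1
Reactants: 1 pent-1-en-3-one
Product: 2 (Z)-3-(triisopropylsilyloxy)penta-1,3-diene
Conditions: TIPSOTf, Et3N, CH2Cl2, 0 °C
Reagents that add atoms: triisopropylsilyl trifluoromethanesulfonate, CC(C)[Si](C(C)C)(C(C)C)OS(=O)(=O)C(F)(F)F
Why: Soft enolisation of the ethyl ketone (silyl triflate and amine) should give the (Z)-silyl dienol ether, whose methyl group lies outside the s-cis diene.

Step 2
Reactants: 2 (Z)-3-(triisopropylsilyloxy)penta-1,3-diene; 3 ethyl (2E)-3-methyl-4-oxobut-2-enoate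
Product: 4 Diels–Alder adduct (C1: Me-15 β and CHO α; C10: CO2Et β; C11: Me β; C12 silyl enol ether)
Conditions: (R)-o-tolyl-CBS oxazaborolidine·Tf2NH (10 mol %), CH2Cl2, −78 °C
Reagents that add atoms: none
Why: Catalytic enantioselective Diels–Alder reaction in which the catalyst-bound formyl group sends the nucleophilic diene terminus (C11) to C10 and the silyloxy carbon para to C1, the E dienophile fixes C2 trans to C9, and the catalyst face selection sets C1 and C10 absolutely (C11 is erased in step 6).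

Step 3
Reactants: 4 Diels–Alder adduct
Product: 5 C2 primary alcohol
Conditions: NaBH4, EtOH, −20 °C
Reagents that add atoms: none
Why: Chemoselective borohydride reduction of the aldehyde in the presence of the ester and the silyl enol ether; the cold alcohol is silylated at once so that it cannot close on the C9 ester.

Step 4
Reactants: 5 C2 primary alcohol
Product: 6 C2 TBS ether
Conditions: TBSCl, imidazole, DMF, 0 °C to rt
Reagents that add atoms: tert-butyldimethylsilyl chloride, CC(C)(C)[Si](C)(C)Cl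
Why: Standard silylation of a primary alcohol under conditions that leave the silyl enol ether intact.

Step 5
Reactants: 6 C2 TBS ether
Product: 7 ring-A enone (C12 ketone with C13=C14)
Conditions: Pd(OAc)2 (1.1 equiv), MeCN, rt to 40 °C
Reagents that add atoms: none
Why: Saegusa–Ito oxidation; the oxa-π-allyl palladium species can lose a β-hydrogen only from C14, so the enone forms with a single regiochemistry.

Step 6
Reactants: 7 ring-A enone
Product: 9 cross-conjugated dienyl triflate (C11=C12(OTf)–C13=C14), via potassium dienolate 8 (not isolated)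
Conditions: KHMDS, THF, −78 °C; then PhNTf2
Reagents that add atoms: N-phenylbis(trifluoromethanesulfonimide), O=S(=O)(N(c1ccccc1)S(=O)(=O)C(F)(F)F)C(F)(F)F
Why: Kinetic α′-deprotonation at C11 (no γ-hydrogen exists because C1 is quaternary) and O-triflation of the enolate, which removes the provisional C11 stereocentre.

Step 7
Reactants: 9 cross-conjugated dienyl triflate
Product: 10 ring-A diene ester (C11=C12–C13=C14)
Conditions: Pd(OAc)2 (5 mol %), dppf, Et3SiH, DMF, 60 °C
Reagents that add atoms: none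
Why: Palladium-catalysed hydride reduction of a vinyl triflate, run without amine base so that the doubly activated C10–H is neither epimerised nor shifted into conjugation.

Step 8
Reactants: 10 ring-A diene ester
Product: 11 ring-A cis-diol (11α-OH with Me-20 β; 12α-OH)
Conditions: OsO4 (2 mol %), NMO (1.1 equiv), acetone/H2O, 0 °C
Reagents that add atoms: osmium tetroxide, O=[Os](=O)(=O)=O; N-methylmorpholine N-oxide, C[N+]1([O-])CCOCC1; water, O
Why: Upjohn dihydroxylation in which the electron-rich trisubstituted C11=C12 bond should react before the neopentyl C13=C14 bond, and OsO4 should approach the α face anti to the C10 ester, which sets C11 and C12.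

Step 9
Reactants: 11 ring-A cis-diol
Product: 12 ring-A acetonide ester
Conditions: 2-methoxypropene, PPTS (cat.), CH2Cl2, 0 °C
Reagents that add atoms: 2-methoxypropene, C=C(C)OC
Why: Acetonide formation on a cis-1,2-diol under mild kinetic conditions that spare the primary TBS ether.

Step 10
Reactants: 12 ring-A acetonide ester
Product: 13 ring-A aldehyde (C9 aldehyde β on C10; C2 as CH2OTBS)
Conditions: DIBAL-H (1.1 equiv), toluene, −78 °C; Rochelle salt
Reagents that add atoms: none
Why: Partial reduction of the hindered ester; the aluminium hemiacetal, held by the neighbouring acetonide oxygen, should collapse to the aldehyde only on work-up.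

Step 11
Reactants: 14 methyl (S)-3-hydroxy-2-methylpropanoate
Product: 15 methyl (S)-3-(tert-butyldiphenylsilyloxy)-2-methylpropanoate
Conditions: TBDPSCl, imidazole, DMF, rt
Reagents that add atoms: tert-butyl(chloro)diphenylsilane, CC(C)(C)[Si](Cl)(c1ccccc1)c1ccccc1
Why: Standard silylation; TBDPS is chosen because it tolerates the acetic acid of step 15.

Step 12
Reactants: 15 methyl (S)-3-(tert-butyldiphenylsilyloxy)-2-methylpropanoate
Product: 16 (S)-3-(tert-butyldiphenylsilyloxy)-2-methylpropanal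
Conditions: DIBAL-H, CH2Cl2, −78 °C
Reagents that add atoms: none
Why: Low-temperature DIBAL reduction of the ester to the aldehyde, used crude to keep the α-stereocentre (C17) intact.

Step 13
Reactants: 16 (S)-3-(tert-butyldiphenylsilyloxy)-2-methylpropanal
Product: 17 (R)-tert-butyl[(2-methylbut-3-yn-1-yl)oxy]diphenylsilane
Conditions: dimethyl (1-diazo-2-oxopropyl)phosphonate, K2CO3, MeOH, 0 °C to rt
Reagents that add atoms: dimethyl (1-diazo-2-oxopropyl)phosphonate, CC(=O)C(=[N+]=[N-])P(=O)(OC)OC
Why: Ohira–Bestmann (Seyferth–Gilbert) homologation under mild carbonate conditions, which should not epimerise C17; the new alkyne carbon is C7.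

Step 14
Reactants: 17 (R)-tert-butyl[(2-methylbut-3-yn-1-yl)oxy]diphenylsilane
Product: 19 methyl (R)-5-(tert-butyldiphenylsilyloxy)-4-methylpent-2-ynoate, via lithium acetylide 18 (not isolated)
Conditions: n-BuLi, THF, −78 °C; then ClCO2Me
Reagents that add atoms: methyl chloroformate, COC(=O)Cl
Why: Acylation of a lithium acetylide with a chloroformate, which brings in C6 at the carboxyl level.

Step 15
Reactants: 19 methyl (R)-5-(tert-butyldiphenylsilyloxy)-4-methylpent-2-ynoate
Product: 20 methyl (2Z,4S)-5-(tert-butyldiphenylsilyloxy)-3-iodo-4-methylpent-2-enoate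
Conditions: NaI, AcOH, 70 °C
Reagents that add atoms: sodium iodide, [Na+].[I-]
Why: Conjugate hydroiodination of a ynoate; kinetic anti addition should give the (Z)-β-iodoenoate with iodine on C8 cis to the ester.

Step 16
Reactants: 13 ring-A aldehyde; 20 methyl (2Z,4S)-5-(tert-butyldiphenylsilyloxy)-3-iodo-4-methylpent-2-enoate
Product: 22 butenolide (C6 lactone carbonyl; O9 ring oxygen; C7=C8; C9 as in the target), via C9 hydroxy (Z)-enoate 21 (not isolated)
Conditions: CrCl2, NiCl2 (cat.), (S)-Kishi oxazoline sulfonamide ligand, Et3N, THF, rt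
Reagents that add atoms: none
Why: Nozaki–Hiyama–Kishi coupling in which the alkenylchromium species adds only to the aldehyde and the cis γ-hydroxy ester closes to the butenolide; C9 is set by the chiral sulfonamide–chromium complex (reagent control), in the same sense as Felkin attack anti to the C1 branch.

Step 17
Reactants: 22 butenolide
Product: 23 7,8-dihydroxy lactone (O7 and O8 cis to each other and trans to C10)
Conditions: KMnO4, 18-crown-6, CH2Cl2, −40 °C; aq. NaHSO3
Reagents that add atoms: potassium permanganate, [K+].[O-][Mn](=O)(=O)=O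
Why: Permanganate cis-dihydroxylation of a butenolide, which is fastest at the electron-poor conjugated alkene (the shielded C13=C14 bond should remain) and should occur on the lactone face anti to the bulky ring-A substituent on C9, setting C8 and C7 as in the target.

Step 18
Reactants: 23 7,8-dihydroxy lactone
Product: 24 C7 TBS ether (C8 tertiary hydroxyl free)
Conditions: TBSOTf (1.1 equiv), 2,6-lutidine, CH2Cl2, −78 °C
Reagents that add atoms: tert-butyldimethylsilyl trifluoromethanesulfonate, CC(C)(C)[Si](C)(C)OS(=O)(=O)C(F)(F)F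
Why: Silylation of the secondary α-hydroxyl in preference to the tertiary C8 hydroxyl on steric grounds.

Step 19
Reactants: 24 C7 TBS ether
Product: 25 triol (C6 primary, C8 tertiary and C9 secondary hydroxyls)
Conditions: DIBAL-H (4 equiv), CH2Cl2, −78 to 0 °C
Reagents that add atoms: none
Why: Exhaustive hydride reduction of the γ-lactone to the diol; the weakly nucleophilic aluminium alkoxides should suppress 1,2-silyl migration from O7.

Step 20
Reactants: 25 triol
Product: 26 C8/C9 acetonide with free C6 primary alcohol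
Conditions: 2,2-dimethoxypropane, PPTS (cat.), acetone, rt
Reagents that add atoms: 2,2-dimethoxypropane, COC(C)(C)OC
Why: Thermodynamic ketalisation, which should prefer the 1,2-dioxolane on O8/O9 over the 1,3-dioxane on O6/O8 (syn-axial methyl) and leave the primary hydroxyl free.

Step 21
Reactants: 26 C8/C9 acetonide with free C6 primary alcohol
Product: 27 C6 aldehyde (α-silyloxy aldehyde)
Conditions: Dess–Martin periodinane, NaHCO3, CH2Cl2, 0 °C to rt
Reagents that add atoms: none
Why: Buffered Dess–Martin oxidation of a primary alcohol, mild enough to keep the C7 stereocentre.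

Step 22
Reactants: 27 C6 aldehyde
Product: 28 (6S)-isopropenyl carbinol (O6 and O7 anti in the zigzag)
Conditions: isopropenylmagnesium bromide, THF, −78 °C
Reagents that add atoms: isopropenylmagnesium bromide, C=C(C)[Mg]Br
Why: Grignard addition to an α-silyloxy aldehyde under non-chelation (Cornforth/Felkin–Anh) control, with the C7–O bond anti to the carbonyl and the nucleophile anti to the quaternary C8, which should give the 6,7-anti carbinol.

Step 23
Reactants: 28 (6S)-isopropenyl carbinol
Product: 29 diol (C2 primary and C6 secondary hydroxyls)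
Conditions: HF·pyridine, pyridine, THF, 0 °C to rt
Reagents that add atoms: none
Why: Buffered HF·pyridine should cleave the primary TBS ether before the hindered secondary TBS ether at C7 and the TBDPS ether, and does not touch acetonides.

Step 24
Reactants: 29 diol
Product: 31 seco acid (C2 carboxylic acid and free C6 hydroxyl), via C2 aldehyde 30 (not isolated)
Conditions: TEMPO (cat.), PhI(OAc)2, CH2Cl2, rt; then NaClO2, NaH2PO4, 2-methyl-2-butene, t-BuOH/H2O
Reagents that add atoms: sodium chlorite, [Na+].[O-]Cl=O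
Why: TEMPO/PhI(OAc)2 oxidation is selective for the primary carbinol over the hindered secondary C6 carbinol, and Pinnick oxidation then converts the non-enolisable aldehyde to the acid without touching alkenes (scavenger) or alcohols.

Step 25
Reactants: 31 seco acid
Product: 33 eight-membered lactone (O6 acylated by C2), via mixed anhydride 32 (not isolated)
Conditions: MNBA, DMAP, toluene (2 mM, syringe pump), rt to 40 °C
Reagents that add atoms: none
Why: Shiina macrolactonisation, which is effective for α,α-disubstituted acids; the trans ring-A fusion and the C8/C9 acetonide restrict the seven-atom tether so that C6–OH can reach the activated C2 carbonyl, and C6 keeps its configuration.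

Step 26
Reactants: 33 eight-membered lactone
Product: 34 2-methylene oxocane (exocyclic enol ether at C2; isopropenyl on C6)
Conditions: Cp2TiMe2 (3 equiv), toluene, 70 °C, dark
Reagents that add atoms: dimethyltitanocene, C[Ti](C)(C1C=CC=C1)C1C=CC=C1
Why: Petasis methylenation of the only carbonyl group present, under non-basic and non-acidic conditions that spare the acid-labile enol ether, silyl ethers and acetonides.

Step 27
Reactants: 34 2-methylene oxocane
Product: 35 ten-membered C2 ketone with the (Z)-C5=C6 alkene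
Conditions: xylenes (degassed), BHT, base-washed sealed tube, 170–180 °C
Reagents that add atoms: none
Why: Concerted [3,3]-sigmatropic (Claisen) shift of the allyl vinyl ether C3=C2–O–C6–C5=C4, in which the C3–C4 σ-bond forms as O–C6 breaks, the former ring oxygen becomes the C2 carbonyl and C5=C6 becomes the ring alkene; the closest known reaction type is the thermal Claisen ring expansion of 2-methylene-6-vinyltetrahydropyrans to cyclooct-4-enones, here taken one ring size up (8 to 10). The ten-membered carbocycle is closed by ring expansion through a bicyclo[5.3.1]-like chair transition state, with the new bond made between two exocyclic termini held close by the oxocane, so it is not an end-to-end cyclisation and needs no high dilution. No stereocentre is created: C6 is destroyed and C1, C7–C12 and C17 are spectators. The selectivity required is Z over E at C5=C6, and it is secured because the five-carbon bridge C1–C10–C9–C8–C7 can span C2 and C6 only when C7 is pseudoaxial on the chair, which places C7 cis to C4; with the (6S) configuration the C7 silyloxy group then points away from the six-atom array. The exocyclic enol ether cannot migrate into the ring because C1 is quaternary, and base-washed glass should prevent acid-catalysed hydrolysis.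

Step 28
Reactants: 35 ten-membered C2 ketone
Product: 36 (2R)-alcohol
Conditions: (S)-Me-CBS (0.5 equiv), catecholborane, toluene, −78 to −40 °C
Reagents that add atoms: none
Why: Corey–Bakshi–Shibata reduction under reagent control, with the quaternary C1 as the large and C3H2 as the small substituent, so that the (S)-catalyst should deliver hydride to give the 2R carbinol; catecholborane does not hydroborate the hindered alkenes at this temperature.

Step 29
Reactants: 36 (2R)-alcohol
Product: 37 triol (C2, C7 and C19 hydroxyls; both acetonides kept)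
Conditions: TBAF, THF, 0 °C to rt
Reagents that add atoms: none
Why: Fluoride cleavage of the C7 TBS ether and the C19 TBDPS ether, with the acetonides untouched.

Step 30
Reactants: 37 triol
Product: 39 7,19-γ-lactone (C2 hydroxyl free), via lactol 38 (not isolated)
Conditions: TEMPO (cat.), PhI(OAc)2 (2.5 equiv), CH2Cl2, rt
Reagents that add atoms: none
Why: Oxidative lactonisation of a 1,4-diol, in which the primary C19 alcohol is oxidised first, the aldehyde closes on O7 and the lactol is oxidised further; O9 is locked in the acetonide so only the 7,19-lactone can form, and the hindered C2 carbinol is not oxidised.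

Step 31
Reactants: 39 7,19-γ-lactone
Product: 40 pentaol (C2, C8, C9, C11 and C12 hydroxyls)
Conditions: AcOH/H2O (4:1), 45 °C
Reagents that add atoms: none
Why: Mild aqueous acid hydrolysis of both acetonides, under conditions too weak to ionise the allylic C7–O and C12–O bonds or to protonate the trisubstituted alkene.

Step 32
Reactants: 40 pentaol
Product: 41 CNP0129620.2 (2,9,12-tri-O-acetyl-8,11-dihydroxybriara-5(Z),13-dien-19,7-olide)
Conditions: Ac2O, pyridine, DMAP (cat.), CH2Cl2, 0 °C to rt
Reagents that add atoms: acetic anhydride, CC(=O)OC(C)=O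
Why: Acetylation of the three secondary hydroxyls (C2, C9, C12); the tertiary C8 and C11 hydroxyls should not react under these conditions.

**Compound list**

1 | pent-1-en-3-one | C=CC(=O)CC | starting material
2 | (Z)-3-(triisopropylsilyloxy)penta-1,3-diene | C=C/C(O[Si](C(C)C)(C(C)C)C(C)C)=C/C | intermediate
3 | ethyl (2E)-3-methyl-4-oxobut-2-enoate | CCOC(=O)/C=C(\C)C=O | starting material
4 | Diels–Alder adduct: ethyl 6-formyl-2,6-dimethyl-3-(triisopropylsilyloxy)cyclohex-3-ene-1-carboxylate (Me-15 β, CHO α, CO2Et β, Me-20 β) | CCOC(=O)[C@H]1[C@@H](C)C(O[Si](C(C)C)(C(C)C)C(C)C)=CC[C@]1(C)C=O | intermediate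
5 | C2 primary alcohol of 4 | CCOC(=O)[C@H]1[C@@H](C)C(O[Si](C(C)C)(C(C)C)C(C)C)=CC[C@]1(C)CO | intermediate
6 | C2 TBS ether | CCOC(=O)[C@H]1[C@@H](C)C(O[Si](C(C)C)(C(C)C)C(C)C)=CC[C@]1(C)CO[Si](C)(C)C(C)(C)C | intermediate
7 | ring-A enone (C12=O, C13=C14) | CCOC(=O)[C@H]1[C@@H](C)C(=O)C=C[C@]1(C)CO[Si](C)(C)C(C)(C)C | intermediate
8 | potassium dienolate of 7 | CCOC(=O)[C@H]1C(C)=C([O-])C=C[C@]1(C)CO[Si](C)(C)C(C)(C)C.[K+] | intermediate
9 | dienyl triflate | CCOC(=O)[C@H]1C(C)=C(OS(=O)(=O)C(F)(F)F)C=C[C@]1(C)CO[Si](C)(C)C(C)(C)C | intermediate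
10 | ring-A diene ester | CCOC(=O)[C@H]1C(C)=CC=C[C@]1(C)CO[Si](C)(C)C(C)(C)C | intermediate
11 | ring-A cis-diol (11α-OH, 12α-OH) | CCOC(=O)[C@H]1[C@](C)(O)[C@H](O)C=C[C@]1(C)CO[Si](C)(C)C(C)(C)C | intermediate
12 | ring-A acetonide ester | CCOC(=O)[C@H]1[C@]2(C)OC(C)(C)O[C@@H]2C=C[C@]1(C)CO[Si](C)(C)C(C)(C)C | intermediate
13 | ring-A aldehyde (C9 aldehyde) | O=C[C@H]1[C@]2(C)OC(C)(C)O[C@@H]2C=C[C@]1(C)CO[Si](C)(C)C(C)(C)C | intermediate
14 | methyl (S)-3-hydroxy-2-methylpropanoate | COC(=O)[C@@H](C)CO | starting material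
15 | methyl (S)-3-(tert-butyldiphenylsilyloxy)-2-methylpropanoate | COC(=O)[C@@H](C)CO[Si](c1ccccc1)(c1ccccc1)C(C)(C)C | intermediate
16 | (S)-3-(tert-butyldiphenylsilyloxy)-2-methylpropanal | O=C[C@@H](C)CO[Si](c1ccccc1)(c1ccccc1)C(C)(C)C | intermediate
17 | (R)-tert-butyl[(2-methylbut-3-yn-1-yl)oxy]diphenylsilane | C#C[C@@H](C)CO[Si](c1ccccc1)(c1ccccc1)C(C)(C)C | intermediate
18 | lithium acetylide of 17 | [Li]C#C[C@@H](C)CO[Si](c1ccccc1)(c1ccccc1)C(C)(C)C | intermediate
19 | methyl (R)-5-(tert-butyldiphenylsilyloxy)-4-methylpent-2-ynoate | COC(=O)C#C[C@@H](C)CO[Si](c1ccccc1)(c1ccccc1)C(C)(C)C | intermediate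
20 | methyl (2Z,4S)-5-(tert-butyldiphenylsilyloxy)-3-iodo-4-methylpent-2-enoate | COC(=O)/C=C(\I)[C@@H](C)CO[Si](c1ccccc1)(c1ccccc1)C(C)(C)C | intermediate
21 | C9 hydroxy (Z)-enoate (open form of 22) | COC(=O)/C=C(/[C@@H](C)CO[Si](c1ccccc1)(c1ccccc1)C(C)(C)C)[C@H](O)[C@H]1[C@]2(C)OC(C)(C)O[C@@H]2C=C[C@]1(C)CO[Si](C)(C)C(C)(C)C | intermediate
22 | butenolide (C6 carbonyl, O9 ring oxygen, C7=C8) | O=C1O[C@H]([C@H]2[C@]3(C)OC(C)(C)O[C@@H]3C=C[C@]2(C)CO[Si](C)(C)C(C)(C)C)C([C@@H](C)CO[Si](c2ccccc2)(c2ccccc2)C(C)(C)C)=C1 | intermediate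
23 | 7,8-dihydroxy lactone | O=C1O[C@H]([C@H]2[C@]3(C)OC(C)(C)O[C@@H]3C=C[C@]2(C)CO[Si](C)(C)C(C)(C)C)[C@](O)([C@@H](C)CO[Si](c2ccccc2)(c2ccccc2)C(C)(C)C)[C@H]1O | intermediate
24 | C7 TBS ether of 23 | O=C1O[C@H]([C@H]2[C@]3(C)OC(C)(C)O[C@@H]3C=C[C@]2(C)CO[Si](C)(C)C(C)(C)C)[C@](O)([C@@H](C)CO[Si](c2ccccc2)(c2ccccc2)C(C)(C)C)[C@H]1O[Si](C)(C)C(C)(C)C | intermediate
25 | triol (C6, C8, C9 hydroxyls) | OC[C@H](O[Si](C)(C)C(C)(C)C)[C@@](O)([C@@H](C)CO[Si](c1ccccc1)(c1ccccc1)C(C)(C)C)[C@H](O)[C@H]1[C@]2(C)OC(C)(C)O[C@@H]2C=C[C@]1(C)CO[Si](C)(C)C(C)(C)C | intermediate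
26 | C8/C9 acetonide, C6 primary alcohol | OC[C@H](O[Si](C)(C)C(C)(C)C)[C@]1([C@@H](C)CO[Si](c2ccccc2)(c2ccccc2)C(C)(C)C)OC(C)(C)O[C@@H]1[C@H]2[C@]3(C)OC(C)(C)O[C@@H]3C=C[C@]2(C)CO[Si](C)(C)C(C)(C)C | intermediate
27 | C6 aldehyde | O=C[C@H](O[Si](C)(C)C(C)(C)C)[C@]1([C@@H](C)CO[Si](c2ccccc2)(c2ccccc2)C(C)(C)C)OC(C)(C)O[C@@H]1[C@H]2[C@]3(C)OC(C)(C)O[C@@H]3C=C[C@]2(C)CO[Si](C)(C)C(C)(C)C | intermediate
28 | (6S)-isopropenyl carbinol | C=C(C)[C@H](O)[C@H](O[Si](C)(C)C(C)(C)C)[C@]1([C@@H](C)CO[Si](c2ccccc2)(c2ccccc2)C(C)(C)C)OC(C)(C)O[C@@H]1[C@H]2[C@]3(C)OC(C)(C)O[C@@H]3C=C[C@]2(C)CO[Si](C)(C)C(C)(C)C | intermediate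
29 | diol (C2 and C6 hydroxyls) | C=C(C)[C@H](O)[C@H](O[Si](C)(C)C(C)(C)C)[C@]1([C@@H](C)CO[Si](c2ccccc2)(c2ccccc2)C(C)(C)C)OC(C)(C)O[C@@H]1[C@H]2[C@]3(C)OC(C)(C)O[C@@H]3C=C[C@]2(C)CO | intermediate
30 | C2 aldehyde | C=C(C)[C@H](O)[C@H](O[Si](C)(C)C(C)(C)C)[C@]1([C@@H](C)CO[Si](c2ccccc2)(c2ccccc2)C(C)(C)C)OC(C)(C)O[C@@H]1[C@H]2[C@]3(C)OC(C)(C)O[C@@H]3C=C[C@]2(C)C=O | intermediate
31 | seco acid | C=C(C)[C@H](O)[C@H](O[Si](C)(C)C(C)(C)C)[C@]1([C@@H](C)CO[Si](c2ccccc2)(c2ccccc2)C(C)(C)C)OC(C)(C)O[C@@H]1[C@H]2[C@]3(C)OC(C)(C)O[C@@H]3C=C[C@]2(C)C(=O)O | intermediate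
32 | mixed anhydride of 31 with 2-methyl-6-nitrobenzoic acid | C=C(C)[C@H](O)[C@H](O[Si](C)(C)C(C)(C)C)[C@]1([C@@H](C)CO[Si](c2ccccc2)(c2ccccc2)C(C)(C)C)OC(C)(C)O[C@@H]1[C@H]2[C@]3(C)OC(C)(C)O[C@@H]3C=C[C@]2(C)C(=O)OC(=O)c1c(C)cccc1[N+](=O)[O-] | intermediate
33 | eight-membered lactone | CC1(C)O[C@@H]2[C@H]3[C@]4(C)OC(C)(C)O[C@@H]4C=C[C@]3(C)C(=O)O[C@@H](C(C)=C)[C@H](O[Si](C)(C)C(C)(C)C)[C@@]2(O1)[C@@H](C)CO[Si](c1ccccc1)(c1ccccc1)C(C)(C)C | intermediate
34 | 2-methylene-6-isopropenyl oxocane (Claisen precursor) | CC1(C)O[C@@H]2[C@H]3[C@]4(C)OC(C)(C)O[C@@H]4C=C[C@]3(C)C(=C)O[C@@H](C(C)=C)[C@H](O[Si](C)(C)C(C)(C)C)[C@@]2(O1)[C@@H](C)CO[Si](c1ccccc1)(c1ccccc1)C(C)(C)C | intermediate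
35 | ten-membered (Z)-alkenyl C2 ketone | CC1(C)O[C@@H]2[C@H]3[C@]4(C)OC(C)(C)O[C@@H]4C=C[C@]3(C)C(=O)CC/C(C)=C\[C@H](O[Si](C)(C)C(C)(C)C)[C@@]2(O1)[C@@H](C)CO[Si](c1ccccc1)(c1ccccc1)C(C)(C)C | intermediate
36 | (2R)-alcohol | CC1(C)O[C@@H]2[C@H]3[C@]4(C)OC(C)(C)O[C@@H]4C=C[C@]3(C)[C@H](O)CC/C(C)=C\[C@H](O[Si](C)(C)C(C)(C)C)[C@@]2(O1)[C@@H](C)CO[Si](c1ccccc1)(c1ccccc1)C(C)(C)C | intermediate
37 | triol (C2, C7, C19 hydroxyls) | CC1(C)O[C@@H]2[C@H]3[C@]4(C)OC(C)(C)O[C@@H]4C=C[C@]3(C)[C@H](O)CC/C(C)=C\[C@H](O)[C@@]2(O1)[C@@H](C)CO | intermediate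
38 | lactol (anomeric mixture) | CC1(C)O[C@@H]2[C@H]3[C@]4(C)OC(C)(C)O[C@@H]4C=C[C@]3(C)[C@H](O)CC/C(C)=C\[C@@H]5OC(O)[C@H](C)[C@]52O1 | intermediate
39 | 7,19-γ-lactone bis-acetonide | CC1(C)O[C@@H]2[C@H]3[C@]4(C)OC(C)(C)O[C@@H]4C=C[C@]3(C)[C@H](O)CC/C(C)=C\[C@@H]5OC(=O)[C@H](C)[C@]52O1 | intermediate
40 | pentaol | O[C@@H]1[C@H]2[C@](C)(O)[C@H](O)C=C[C@]2(C)[C@H](O)CC/C(C)=C\[C@@H]2OC(=O)[C@H](C)[C@]21O | intermediate
41 | CNP0129620.2 | CC(=O)O[C@@H]1[C@H]2[C@](C)(O)[C@H](OC(C)=O)C=C[C@]2(C)[C@H](OC(C)=O)CC/C(C)=C\[C@@H]2OC(=O)[C@H](C)[C@]21O | target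

**Step count and risks**

Total: 32 steps. Longest linear sequence: 27 steps (steps 1–10 and 16–32).

Steps most likely to fail:

1. Step 27 (Claisen ring expansion). The heavily substituted oxocane may not reach the chair transition state below the temperature at which retro-ene cleavage across O–C6 or general decomposition sets in, so conversion could stall or material could be lost. Fallback (B-alkyl Suzuki–Miyaura macrocyclisation, C4–C5 closure), setting out from aldehyde 27 and returning at 35: olefination of 27 with the ylide from (1-iodoethyl)triphenylphosphonium iodide and NaHMDS should give the (Z)-2-iodoalkene F1. HF·pyridine then frees the C2 primary alcohol F2, Dess–Martin oxidation gives the C2 aldehyde F3, and vinylmagnesium bromide gives the C2 allylic alcohol F4 as a mixture of C2 epimers. 9-BBN hydroboration of the vinyl group and intramolecular coupling (Pd(dppf)Cl2, AsPh3, Cs2CO3, DMF/THF/H2O, high dilution) should close the ten-membered ring with retention of the Z geometry to the ring alcohol F5 (C2 epimers), which Dess–Martin oxidation converts to 35.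

2. Step 25 (eight-membered lactonisation). Acyl transfer at the neopentyl C2 carbonyl may be slower than intermolecular acylation, leading to oligomers or to attack at the aryl carbonyl of the mixed anhydride. Fallback (activation of the alcohol instead of the acid), setting out from seco acid 31 and returning at 35: Mitsunobu macrolactonisation (PPh3, DIAD, toluene, slow addition) uses the hindered carboxylate only as an O-nucleophile and should give, with inversion, the (6R)-lactone F6. Petasis methylenation gives the (6R)-enol ether F7, and its Claisen shift through the mirror-image chair (C7 again pseudoaxial) converges on 35 because C6 becomes trigonal.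

3. Step 16 (Ni/Cr coupling). Facial selection at C9 by the chiral chromium complex may be weak against an aldehyde flanked by two quaternary carbons, and the coupling of two hindered partners may be slow. Fallback (separation and equilibration instead of reagent control), setting out from 13 and 20 and returning at 22: the ligand-free coupling (CrCl2, NiCl2 cat., DMSO, rt) should give 22 together with its C9 epimer F8. After chromatographic separation, F8 is equilibrated at the ring γ-carbon with catalytic DBU (through the 2-oxidofuran) and the resulting mixture is recycled to 22.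

**Further compounds**

F1 | step 27 | (Z)-2-iodoalkene (C5 iodide, C5=C6) | C/C(I)=C/[C@H](O[Si](C)(C)C(C)(C)C)[C@]1([C@@H](C)CO[Si](c2ccccc2)(c2ccccc2)C(C)(C)C)OC(C)(C)O[C@@H]1[C@H]2[C@]3(C)OC(C)(C)O[C@@H]3C=C[C@]2(C)CO[Si](C)(C)C(C)(C)C
F2 | step 27 | C2 primary alcohol of F1 | C/C(I)=C/[C@H](O[Si](C)(C)C(C)(C)C)[C@]1([C@@H](C)CO[Si](c2ccccc2)(c2ccccc2)C(C)(C)C)OC(C)(C)O[C@@H]1[C@H]2[C@]3(C)OC(C)(C)O[C@@H]3C=C[C@]2(C)CO
F3 | step 27 | C2 aldehyde | C/C(I)=C/[C@H](O[Si](C)(C)C(C)(C)C)[C@]1([C@@H](C)CO[Si](c2ccccc2)(c2ccccc2)C(C)(C)C)OC(C)(C)O[C@@H]1[C@H]2[C@]3(C)OC(C)(C)O[C@@H]3C=C[C@]2(C)C=O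
F4 | step 27 | C2 allylic alcohol (C2 epimers) | C/C(I)=C/[C@H](O[Si](C)(C)C(C)(C)C)[C@]1([C@@H](C)CO[Si](c2ccccc2)(c2ccccc2)C(C)(C)C)OC(C)(C)O[C@@H]1[C@H]2[C@]3(C)OC(C)(C)O[C@@H]3C=C[C@]2(C)C(O)C=C
F5 | step 27 | ten-membered ring alcohol (C2 epimers) | CC1(C)O[C@@H]2[C@H]3[C@]4(C)OC(C)(C)O[C@@H]4C=C[C@]3(C)C(O)CC/C(C)=C\[C@H](O[Si](C)(C)C(C)(C)C)[C@@]2(O1)[C@@H](C)CO[Si](c1ccccc1)(c1ccccc1)C(C)(C)C
F6 | step 25 | (6R)-eight-membered lactone | CC1(C)O[C@@H]2[C@H]3[C@]4(C)OC(C)(C)O[C@@H]4C=C[C@]3(C)C(=O)O[C@H](C(C)=C)[C@H](O[Si](C)(C)C(C)(C)C)[C@@]2(O1)[C@@H](C)CO[Si](c1ccccc1)(c1ccccc1)C(C)(C)C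
F7 | step 25 | (6R)-2-methylene oxocane | CC1(C)O[C@@H]2[C@H]3[C@]4(C)OC(C)(C)O[C@@H]4C=C[C@]3(C)C(=C)O[C@H](C(C)=C)[C@H](O[Si](C)(C)C(C)(C)C)[C@@]2(O1)[C@@H](C)CO[Si](c1ccccc1)(c1ccccc1)C(C)(C)C
F8 | step 16 | C9 epimer of butenolide 22 | O=C1O[C@@H]([C@H]2[C@]3(C)OC(C)(C)O[C@@H]3C=C[C@]2(C)CO[Si](C)(C)C(C)(C)C)C([C@@H](C)CO[Si](c2ccccc2)(c2ccccc2)C(C)(C)C)=C1
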